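Count every amount as a fraction of the substrate charged and follow the fraction left. Target is its complement, for in the runs the two readings sum to about one, as with 65.8% and 32.8% at 5.00 h in winter.

| flask | substrate | gas | free catalyst | remark | time |
|---|---|---|---|---|---|
| midnight | 0.050 M (in portions, 4) | 32 mM (held) | 4.5 mM | run made earlier; portions every 25 min |  |
| summer | 0.075 M (in portions, 4) | 32 mM (held) | 4.5 mM | run made earlier; portions every 25 min |  |
| winter | 0.10 M (in portions, 4) | 32 mM (held) | 6.8 mM | run made earlier; portions every 25 min |  |
| Monday's | 0.10 M | 32 mM | 4.5 mM | everything together at the start | 12 h |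
| Thursday's | 0.10 M (in portions, 4) | 32 mM (held) | 4.5 mM | the portions of substrate follow each other after 25 min, the first at the start | 6.0 h |

| run | time / h | target / % | substrate / % |
|---|---|---|---|
| midnight | 1.33 | 12.3 | 84.8 |
| midnight | 2.50 | 29.4 | 68.0 |
| midnight | 4.00 | 47.9 | 47.5 |
| midnight | 5.00 | 61.5 | 39.6 |
| summer | 0.667 | 4.8 | 45.4 |
| summer | 1.50 | 14.5 | 85.3 |
| summer | 3.00 | 35.1 | 65.5 |
| summer | 5.00 | 54.7 | 44.4 |
| winter | 1.33 | 12.9 | 84.1 |
| winter | 2.50 | 34.8 | 65.2 |
| winter | 4.00 | 55.7 | 44.0 |
| winter | 5.00 | 65.8 | 32.8 |

(each reading ± 1 percentage point)

- the numbers in the tables scatter with a standard deviation of 1 percentage point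
- at the start none of the gas is in solution

1. which one finishes higher in amount of target, in percent of the substrate charged ("neither" within 2 percentage points) (Monday's / Thursday's / neither)
2. amount of target at the end, in percent of the substrate charged, Monday's
3. amount of target at the end, in percent of the substrate charged, Thursday's

Take the run slowly. In the first instants no gas is in solution and substrate is still arriving, so the fraction left says little yet: at 0.667 h the summer run shows 45.4% with two of the 4 portions in. The last portion is in after 1.25 h.

In the middle, watch the ratio of two fractions left. In winter the fraction falls from 65.2% at 2.50 h to 32.8% at 5.00 h. Take the logarithm of that ratio, divide by the time between, and scale from 6.8 mM of free catalyst to 4.5 mM. This gives 0.182 h⁻¹, the decay constant of the fraction left, a pseudo-first-order constant as read from the readings. The summer run, at 4.5 mM itself, gives 0.194 h⁻¹ from its last two readings.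

Now the end. Count catalyst times time as the clock, so that winter's 4.00 h equals 6.04 h at 4.5 mM. Thursday's then leaves about 44.0%, and my reckoning gives 56.0% of target. Read Monday's gas as the same saturation level, since winter made 65.8 mM of target, more than 32 mM. Monday's feeding differs, but the portions span less than its 12 h. Run the constant onward to 12 h: Monday's leaves 14.9%, so it reaches 85.1%.

The forecast stands near mine on Thursday's and parts on Monday's: Thursday's higher, with 31% for Monday's and 58% for Thursday's, for “I read it as a single 32 mM charge”.

The flask gives Monday's higher, with 90.5% for Monday's and 58.8% for Thursday's.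

    reagent + free catalyst ⇌ catalyst intermediate A (K = 16.0 L mol⁻¹, k = 290 L mol⁻¹ h⁻¹)
    substrate + catalyst intermediate A ⇌ catalyst intermediate B (K = 11.0 L mol⁻¹, k = 6600 L mol⁻¹ h⁻¹)
    catalyst intermediate B → free catalyst + target (k = 19.0 h⁻¹)
    gas ⇌ reagent, rate k4*(csat - [reagent]) (kL = 3.10 h⁻¹)
    catalyst intermediate B + target → spent catalyst (k = 0.280 L mol⁻¹ h⁻¹)

In Monday's, reagent still stands at 0.0311 M at 12.0 h, with 90.5 mM of target made. Monday's longer time is the largest single effect : Monday's gives 90.5% of target in its 12 h and 61.0% without that difference in time, stopped at Thursday's 6.0 h, and the way substrate goes in is not the reason. From Monday's 38.5% left at that time, the constant gives 12.9% left at 12.0 h, against 9.22% in the flask. Scaled to 1.10 mM of free catalyst, it gives 58.6% left in that neighbour of Monday's, which holds 63%.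

The data were computed for an exercise, and the scatter is random.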